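**Retrosynthetic overview**

1. Target (rings: A 3-hydroxyphenyl, B 1,4-phenylene, C oxygenated central ring, D catechol) ⇒ its tetramethyl ether by fourfold O-demethylation.
2. A–CH2CH2–B bridge ⇒ stilbene ⇒ α-arylcinnamic acid ⇒ Perkin-type aldol condensation of a B–C–D diaryl ether aldehyde with 3-methoxyphenylacetic acid (key C–C bond, two fragments joined).
3. B–O–C diaryl ether ⇒ SNAr of the C–D bibenzyl phenol on 4-fluorobenzaldehyde.
4. C–CH2CH2–D bridge ⇒ the same aldol condensation / decarboxylation / hydrogenation sequence from isovanillin and 2,3-dimethoxyphenylacetic acid.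
5. No ring is constructed; the four purchased benzene rings are connected in the order C+D, then B, then A.

Assumption: the target has no stereocentre and no configured double bond, so "the single enantiomer given" is taken to mean the achiral compound as drawn.

**Route**

Step 1
Reactants: 1 isovanillin (3-hydroxy-4-methoxybenzaldehyde); 2 2,3-dimethoxyphenylacetic acid
Product: 5 (E)-2-(2,3-dimethoxyphenyl)-3-(3-hydroxy-4-methoxyphenyl)prop-2-enoic acid, via 3-acetoxy-4-methoxybenzaldehyde 3 (not isolated), via O-acetyl acrylic acid 4 (not isolated)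
Conditions: Ac2O, Et3N, 120 °C, 5 h, N2; then 2 M aq NaOH, rt, 1 h; then conc. HCl to pH 1
Reagents that add atoms: none
Why: Perkin-type aldol condensation in which the mixed-anhydride enolate of 2 adds to the aldehyde of 3 (1 is O-acetylated at once by Ac2O), elimination gives the E acid 4 with the two aryl groups cis, and hydroxide then cleaves the aryl acetate; no stereocentre is formed.

Step 2
Reactants: 5 (E)-2-(2,3-dimethoxyphenyl)-3-(3-hydroxy-4-methoxyphenyl)prop-2-enoic acid
Product: 6 5-[(Z)-2-(2,3-dimethoxyphenyl)ethenyl]-2-methoxyphenol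
Conditions: Cu powder, quinoline, 200–210 °C, 2 h, N2
Reagents that add atoms: none
Why: Copper/quinoline protodecarboxylation of an α-arylcinnamic acid replaces CO2H by H with retention through a vinylcopper species to give the Z-stilbene, and any E isomer formed thermally converges to the same bibenzyl in step 3.

Step 3
Reactants: 6 5-[(Z)-2-(2,3-dimethoxyphenyl)ethenyl]-2-methoxyphenol
Product: 7 5-[2-(2,3-dimethoxyphenyl)ethyl]-2-methoxyphenol
Conditions: H2 (1 atm), 10% Pd/C, EtOAc–MeOH, rt
Reagents that add atoms: none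
Why: Heterogeneous catalytic hydrogenation saturates the stilbene C=C while aryl methyl ethers and the free phenol are inert.

Step 4
Reactants: 7 5-[2-(2,3-dimethoxyphenyl)ethyl]-2-methoxyphenol; 8 4-fluorobenzaldehyde
Product: 9 4-{5-[2-(2,3-dimethoxyphenyl)ethyl]-2-methoxyphenoxy}benzaldehyde
Conditions: K2CO3, DMF, 140 °C, 12 h, N2
Reagents that add atoms: none
Why: Nucleophilic aromatic substitution (SNAr) in which the phenoxide of 7 displaces fluoride para to the activating formyl group through a Meisenheimer complex, giving the diaryl ether.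

Step 5
Reactants: 9 4-{5-[2-(2,3-dimethoxyphenyl)ethyl]-2-methoxyphenoxy}benzaldehyde; 10 3-methoxyphenylacetic acid
Product: 11 (E)-3-(4-{5-[2-(2,3-dimethoxyphenyl)ethyl]-2-methoxyphenoxy}phenyl)-2-(3-methoxyphenyl)prop-2-enoic acid
Conditions: Ac2O, Et3N, 120 °C, 6 h, N2; then H2O, 80 °C; aq HCl work-up
Reagents that add atoms: none
Why: Perkin-type aldol condensation in which the mixed-anhydride enolate of 10 adds to the non-enolisable aldehyde 9 and elimination gives the E α-arylcinnamic acid, forming the key C–C bond that joins the A-ring fragment to the B–C–D fragment.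

Step 6
Reactants: 11 (E)-3-(4-{5-[2-(2,3-dimethoxyphenyl)ethyl]-2-methoxyphenoxy}phenyl)-2-(3-methoxyphenyl)prop-2-enoic acid
Product: 12 1,2-dimethoxy-3-[2-(4-methoxy-3-{4-[(Z)-2-(3-methoxyphenyl)ethenyl]phenoxy}phenyl)ethyl]benzene
Conditions: Cu powder, quinoline, 200–210 °C, 2–3 h, N2
Reagents that add atoms: none
Why: Copper/quinoline protodecarboxylation again replaces the vinylic CO2H by H with retention to give the Z-stilbene, the diaryl ether and methyl ethers being thermally stable, and any E isomer converges in step 7.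

Step 7
Reactants: 12 1,2-dimethoxy-3-[2-(4-methoxy-3-{4-[(Z)-2-(3-methoxyphenyl)ethenyl]phenoxy}phenyl)ethyl]benzene
Product: 13 1,2-dimethoxy-3-[2-(4-methoxy-3-{4-[2-(3-methoxyphenyl)ethyl]phenoxy}phenyl)ethyl]benzene
Conditions: H2 (1 atm), 10% Pd/C, EtOAc, rt
Reagents that add atoms: none
Why: Catalytic hydrogenation reduces the stilbene C=C, and there is no benzyl ether, halide or other hydrogenolysable group in the molecule.

Step 8
Reactants: 13 1,2-dimethoxy-3-[2-(4-methoxy-3-{4-[2-(3-methoxyphenyl)ethyl]phenoxy}phenyl)ethyl]benzene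
Product: 14 3-[2-(4-hydroxy-3-{4-[2-(3-hydroxyphenyl)ethyl]phenoxy}phenyl)ethyl]benzene-1,2-diol (target)
Conditions: BBr3 (10 equiv), CH2Cl2, −78 °C → rt, 12 h; then ice-water
Reagents that add atoms: none
Why: Lewis-acid ether cleavage in which BBr3 complexes each ArO–Me oxygen and bromide attacks the methyl carbon (SN2), leaving the diaryl ether and benzylic C–C bonds intact, and aqueous hydrolysis of the aryl borates frees the four phenols.

**Compound list**

1 | isovanillin (3-hydroxy-4-methoxybenzaldehyde) | COc1ccc(C=O)cc1O | starting material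
2 | 2,3-dimethoxyphenylacetic acid | COc1cccc(CC(=O)O)c1OC | starting material
3 | 3-acetoxy-4-methoxybenzaldehyde | COc1ccc(C=O)cc1OC(C)=O | intermediate (not isolated)
4 | (E)-3-(3-acetoxy-4-methoxyphenyl)-2-(2,3-dimethoxyphenyl)prop-2-enoic acid | COc1ccc(/C=C(/C(=O)O)c2cccc(OC)c2OC)cc1OC(C)=O | intermediate (not isolated)
5 | (E)-2-(2,3-dimethoxyphenyl)-3-(3-hydroxy-4-methoxyphenyl)prop-2-enoic acid | COc1ccc(/C=C(/C(=O)O)c2cccc(OC)c2OC)cc1O | intermediate
6 | 5-[(Z)-2-(2,3-dimethoxyphenyl)ethenyl]-2-methoxyphenol | COc1ccc(/C=C\c2cccc(OC)c2OC)cc1O | intermediate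
7 | 5-[2-(2,3-dimethoxyphenyl)ethyl]-2-methoxyphenol | COc1ccc(CCc2cccc(OC)c2OC)cc1O | intermediate
8 | 4-fluorobenzaldehyde | O=Cc1ccc(F)cc1 | starting material
9 | 4-{5-[2-(2,3-dimethoxyphenyl)ethyl]-2-methoxyphenoxy}benzaldehyde | COc1ccc(CCc2cccc(OC)c2OC)cc1Oc1ccc(C=O)cc1 | intermediate
10 | 3-methoxyphenylacetic acid | COc1cccc(CC(=O)O)c1 | starting material
11 | (E)-3-(4-{5-[2-(2,3-dimethoxyphenyl)ethyl]-2-methoxyphenoxy}phenyl)-2-(3-methoxyphenyl)prop-2-enoic acid | OC(=O)/C(=C/c1ccc(Oc2cc(CCc3cccc(OC)c3OC)ccc2OC)cc1)c1cccc(OC)c1 | intermediate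
12 | 1,2-dimethoxy-3-[2-(4-methoxy-3-{4-[(Z)-2-(3-methoxyphenyl)ethenyl]phenoxy}phenyl)ethyl]benzene | COc1cccc(/C=C\c2ccc(Oc3cc(CCc4cccc(OC)c4OC)ccc3OC)cc2)c1 | intermediate
13 | 1,2-dimethoxy-3-[2-(4-methoxy-3-{4-[2-(3-methoxyphenyl)ethyl]phenoxy}phenyl)ethyl]benzene | COc1cccc(CCc2ccc(Oc3cc(CCc4cccc(OC)c4OC)ccc3OC)cc2)c1 | intermediate
14 | 3-[2-(4-hydroxy-3-{4-[2-(3-hydroxyphenyl)ethyl]phenoxy}phenyl)ethyl]benzene-1,2-diol | Oc1cccc(CCc2ccc(Oc3cc(CCc4cccc(O)c4O)ccc3O)cc2)c1 | target

**Summary**

Total step count: 8.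
Longest linear sequence: 8 steps (1 or 2 → 14); 8 and 10 enter at steps 4 and 5.

**Three steps most likely to fail, with fallbacks**

Step 6 (decarboxylation of the large acid 11 above 200 °C; tarring or incomplete conversion). The fallback sets out from 11 and comes back to the route at 13. The acrylic acid double bond of 11 is hydrogenated (H2, Pd/C, EtOAc–MeOH) to racemic 3-(4-{5-[2-(2,3-dimethoxyphenyl)ethyl]-2-methoxyphenoxy}phenyl)-2-(3-methoxyphenyl)propanoic acid F2. This is esterified with 2-mercaptopyridine N-oxide (DCC, cat. DMAP, CH2Cl2, dark) to the Barton ester 2-thioxopyridin-1(2H)-yl 3-(4-{5-[2-(2,3-dimethoxyphenyl)ethyl]-2-methoxyphenoxy}phenyl)-2-(3-methoxyphenyl)propanoate F3. Photolysis of the ester with excess t-BuSH (tungsten lamp, toluene, rt) effects radical-chain reductive decarboxylation to 13, so steps 6 and 7 are replaced by a mild radical sequence.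

Step 5 (Perkin condensation of the electron-rich, bulky aldehyde 9; sluggish reaction or modest yield). The fallback sets out from 9 and comes back at 13. Horner–Wadsworth–Emmons olefination of 9 with commercial diethyl (3-methoxybenzyl)phosphonate (NaH, THF, 0 °C → rt) gives the stilbene 1,2-dimethoxy-3-[2-(4-methoxy-3-{4-[(E)-2-(3-methoxyphenyl)ethenyl]phenoxy}phenyl)ethyl]benzene F1. Hydrogenation of it (H2, Pd/C, EtOAc) gives 13, bypassing 11 and 12.

Step 8 (incomplete fourfold demethylation, or loss of the air-sensitive catechol during work-up). The fallback sets out from 13 and comes back at 14. Compound 13 is fused with neat pyridine hydrochloride (190–200 °C, argon, 3 h), then diluted with dilute aqueous HCl and extracted. This is a Brønsted-acid melt in which chloride dealkylates the protonated ethers, with no boron intermediates to hydrolyse; it makes no new compound (F0).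

**Further compounds**

F1 | step 5 | 1,2-dimethoxy-3-[2-(4-methoxy-3-{4-[(E)-2-(3-methoxyphenyl)ethenyl]phenoxy}phenyl)ethyl]benzene | COc1cccc(/C=C/c2ccc(Oc3cc(CCc4cccc(OC)c4OC)ccc3OC)cc2)c1
F2 | step 6 | racemic 3-(4-{5-[2-(2,3-dimethoxyphenyl)ethyl]-2-methoxyphenoxy}phenyl)-2-(3-methoxyphenyl)propanoic acid | COc1cccc(C(Cc2ccc(Oc3cc(CCc4cccc(OC)c4OC)ccc3OC)cc2)C(=O)O)c1
F3 | step 6 | racemic 2-thioxopyridin-1(2H)-yl 3-(4-{5-[2-(2,3-dimethoxyphenyl)ethyl]-2-methoxyphenoxy}phenyl)-2-(3-methoxyphenyl)propanoate | COc1cccc(C(Cc2ccc(Oc3cc(CCc4cccc(OC)c4OC)ccc3OC)cc2)C(=O)ON2C=CC=CC2=S)c1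
F0 | step 8 | none | none
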